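**Retrosynthetic overview** (locants are those of the target's octahydro-1-benzofuran-2-one core)
1. The acrolein unit comes last, by allylic oxidation of an isopropenyl group; the oxirane and the methacrylate are already in place by then.
2. Key disconnection: the C-3a–C-4 bond. A samarium ketyl from an acyclic aldehyde closes the cyclohexane onto a tethered butenolide and expels a sulfinate in the same step, giving the cis-fused α-methylene lactone and the C-4 carbinol together.
3. The C-7–C-7a bond comes from a vinylogous aldol reaction of an α-quaternary epoxy aldehyde with a 2-silyloxyfuran made from α-methylene-γ-butyrolactone.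
4. The C-5–C-6 bond (tertiary next to quaternary centre) comes from an enantioselective boron ester-enolate Claisen rearrangement of an allyl 3-methylbut-3-enoate built from isoprene monoxide.
5. Ring order: butenolide (carried in intact), oxirane (step 6), cyclohexane (step 13, which also completes the bicyclic lactone).

Assumption: the absolute sense of the first reagent-controlled step (the (R,R)-bromoborane in step 3) is taken as drawn; if it proves opposite, the enantiomeric controller is used with no other change. In the second (step 6), the bishydroxamic acid ligand is defined as the enantiomer that gives the drawn configuration.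

**Step 1**
Reactants: 1 2-methyl-2-vinyloxirane; 2 3-methylbut-3-enoic acid
Product: 3 (2E)-4-hydroxy-3-methylbut-2-en-1-yl 3-methylbut-3-enoate
Conditions: Pd(PPh3)4 (2 mol%), THF, 0 °C to rt
Reagents that add atoms: none
Why: Zerovalent palladium ionises the vinyl epoxide to a π-allyl alkoxide that deprotonates the acid, and the carboxylate adds at the unsubstituted allyl terminus (palladium-catalysed 1,4-addition to a vinyl epoxide), which puts the ester on the CH2 next to CH= and leaves the hydroxyl on the CH2 next to the methyl-bearing carbon, the E alkene being the major isomer (Z isomer and 1,2-adduct are removed by chromatography) and no stereocentre being formed.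

**Step 2**
Reactants: 3 hydroxy ester
Product: 4 (2E)-4-(pivaloyloxy)-3-methylbut-2-en-1-yl 3-methylbut-3-enoate
Conditions: pivaloyl chloride, pyridine, DMAP (cat.), CH2Cl2, 0 °C
Reagents that add atoms: pivaloyl chloride, CC(C)(C)C(=O)Cl
Why: DMAP-catalysed acylation masks the primary alcohol as a pivalate, which has no α-hydrogen and so cannot compete in the soft enolisation of step 3, and no stereocentre is formed.

**Step 3**
Reactants: 4 pivalate ester
Product: 6 (2S,3S)-3-(pivaloyloxymethyl)-3-methyl-2-(prop-1-en-2-yl)pent-4-enoic acid, via boron ketene acetal 5 (not isolated)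
Conditions: (4R,5R)-2-bromo-1,3-bis{[3,5-bis(trifluoromethyl)phenyl]sulfonyl}-4,5-diphenyl-1,3,2-diazaborolidine (1.2 equiv), Et3N, toluene–hexane, −78 to −20 °C; aqueous work-up
Reagents that add atoms: none
Why: This is an enantioselective boron ester-enolate (Ireland-type) Claisen rearrangement in which soft enolisation of the doubly activated CH2 gives the E(O) dienolate, the chair [3,3] transition state with the E allyl unit sets the vicinal tertiary (C-5) and quaternary (C-6) centres in the elemane-type relative configuration (the pattern of geranyl 3-methylbut-3-enoate), and the C2-symmetric sulfonamide ligand on boron selects the enolate face and hence the absolute configuration.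

**Step 4**
Reactants: 6 Claisen acid
Product: 7 (2S,3S)-2-ethenyl-2-methyl-3-(prop-1-en-2-yl)butane-1,4-diol
Conditions: LiAlH4, Et2O, 0 °C
Reagents that add atoms: none
Why: Hydride reduction converts the acid to the primary alcohol and cleaves the pivalate in the same operation, leaving the alkenes and both stereocentres untouched.

**Step 5**
Reactants: 7 diol
Product: 8 (2S,3S)-2-ethenyl-2-methyl-3-(prop-1-en-2-yl)-4-(triethylsilyloxy)butan-1-ol
Conditions: TESCl (1.0 equiv), imidazole, CH2Cl2, −78 °C
Reagents that add atoms: chlorotriethylsilane, CC[Si](Cl)(CC)CC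
Why: Kinetically selective silylation caps the CH2OH on the tertiary carbon, which is much less hindered than the neopentyl CH2OH on the quaternary carbon (bis-silyl and regioisomeric material is desilylated and recycled), and no stereocentre is formed.

**Step 6**
Reactants: 8 mono-silyl diol
Product: 9 (2S,3S)-2-methyl-2-[(2S)-oxiran-2-yl]-3-(prop-1-en-2-yl)-4-(triethylsilyloxy)butan-1-ol
Conditions: VO(OiPr)3 (2 mol%), trans-cyclohexanediamine-derived bishydroxamic acid ligand (4 mol%, the enantiomer that furnishes the (S)-oxirane), cumene hydroperoxide, toluene, 0 °C to rt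
Reagents that add atoms: cumene hydroperoxide, CC(C)(OO)c1ccccc1
Why: In this hydroxyl-directed vanadium-catalysed epoxidation of a homoallylic alcohol the vanadate ester of the free neopentyl alcohol delivers oxygen only to the vinyl group (the isopropenyl group is one atom further away and its nearer oxygen is silylated), and the oxirane stereocentre is set by the chiral ligand reinforced by the substrate, whose vinyl group reacts in the rotamer that turns its CH2 away from the branched C-5 substituent.

**Step 7**
Reactants: 9 epoxy alcohol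
Product: 10 (2R,3S)-2-methyl-2-[(2S)-oxiran-2-yl]-3-(prop-1-en-2-yl)-4-(triethylsilyloxy)butanal
Conditions: Dess–Martin periodinane, CH2Cl2, 0 °C to rt
Reagents that add atoms: none
Why: Dess–Martin oxidation of the primary alcohol gives an aldehyde that cannot epimerise because its α-carbon is quaternary, and the epoxide and silyl ether are inert to the reagent.

**Step 8**
Reactants: 11 α-methylene-γ-butyrolactone
Product: 13 3-[(benzenesulfonyl)methyl]furan-2(5H)-one, via iodo sulfone 12 (not isolated)
Conditions: PhSO2Na, I2, EtOAc–H2O, rt; then Et3N, CH2Cl2, rt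
Reagents that add atoms: sodium benzenesulfinate, [Na+].[O-]S(=O)c1ccccc1
Why: Radical iodosulfonylation (the sulfonyl radical adds to the exocyclic CH2 and iodine caps the tertiary radical) followed by amine-induced dehydroiodination into the ring gives the conjugated butenolide with an allylic sulfone, which is the standard route to 2-(sulfonylmethyl)acrylates applied to a lactone.

**Step 9**
Reactants: 13 sulfonyl butenolide
Product: 14 {3-[(benzenesulfonyl)methyl]furan-2-yl}oxy(trimethyl)silane
Conditions: TMSOTf, Et3N, Et2O, 0 °C; used crude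
Reagents that add atoms: trimethylsilyl trifluoromethanesulfonate, C[Si](C)(C)OS(=O)(=O)C(F)(F)F
Why: Soft enolisation at the γ-CH2 is driven by aromatisation to the 2-silyloxyfuran, the usual preparation of these vinylogous nucleophiles.

**Step 10**
Reactants: 10 epoxy aldehyde; 14 silyloxyfuran
Product: 16 (5R)-3-[(benzenesulfonyl)methyl]-5-{(1S,2S,3S)-1-hydroxy-2-methyl-2-[(2S)-oxiran-2-yl]-3-(prop-1-en-2-yl)-4-(triethylsilyloxy)butyl}furan-2(5H)-one, via trimethylsilyl ether 15 (not isolated)
Conditions: Bu4NOAc (10 mol%), THF, −78 to −40 °C; aqueous citric acid work-up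
Reagents that add atoms: none
Why: In this Lewis-base-triggered vinylogous Mukaiyama aldol reaction the acetate-released furanolate attacks through its γ-carbon in an open antiperiplanar transition state that gives the erythro C-7/C-7a adduct, while the aldehyde face is chosen by a Cornforth–Felkin arrangement (carbonyl anti to the oxirane-bearing substituent, attack anti to the branched C-5 substituent), which sets C-7 as S and C-7a as R before silyl transfer gives the trimethylsilyl ether that the acidic work-up cleaves.

**Step 11**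
Reactants: 16 butenolide carbinol; 17 methacryloyl chloride
Product: 18 methacrylate of 16
Conditions: pyridine, DMAP (cat.), CH2Cl2, 0 °C
Reagents that add atoms: none
Why: DMAP-catalysed acylation of the hindered secondary alcohol installs the methacrylate before the second hydroxyl exists, so the two secondary alcohols never need to be told apart, and pyridine is too weak a base to epimerise the butenolide γ-centre.

**Step 12**
Reactants: 18 silyl ether methacrylate
Product: 19 aldehyde (4-oxo analogue of 18)
Conditions: (COCl)2, DMSO, CH2Cl2, −78 to −40 °C; then Et3N, −78 °C; used at once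
Reagents that add atoms: none
Why: Swern oxidation acts directly on the primary triethylsilyl ether (a known one-step oxidative desilylation) and gives the β,γ-unsaturated aldehyde under cold conditions that neither epimerise C-5 nor move the isopropenyl double bond into conjugation.

**Step 13**
Reactants: 19 aldehyde
Product: 22 (3aR,4S,5S,6R,7S,7aR)-4-hydroxy-6-methyl-3-methylidene-6-[(2S)-oxiran-2-yl]-2-oxo-5-(prop-1-en-2-yl)octahydro-1-benzofuran-7-yl 2-methylprop-2-enoate, via samarium ketyl 20 (not isolated), via lactonyl radical 21 (not isolated)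
Conditions: SmI2 (2.2 equiv, added over 30 min), t-BuOH (2 equiv), THF, −78 °C; pH 7 buffer
Reagents that add atoms: none
Why: Proposed new method: SmI2 reduces the aldehyde to a ketyl that closes the cyclohexane by 6-exo-trig attack on the butenolide β-carbon from the face to which it is tethered (hence the cis ring fusion at C-3a) through a chair transition state with the O–Sm group, the acceptor, the methacrylate and the methyl all equatorial (the C-4 epimer would need O–Sm, the lactone oxygen and the oxirane all syn-axial), and the resulting α-lactonyl radical, or its samarium enolate after a second electron, expels benzenesulfinate to give the exo-methylene directly, the closest known reactions being SmI2 ketyl–olefin cyclisations onto unsaturated esters and lactones and radical allyl transfer from allyl sulfones.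

**Step 14**
Reactants: 22 isopropenyl lactone
Product: 24 target CNP0124638.3, via allylic alcohol 23 (not isolated)
Conditions: SeO2 (0.3 equiv), t-BuOOH, CH2Cl2, rt; then MnO2, CH2Cl2, rt
Reagents that add atoms: tert-butyl hydroperoxide, CC(C)(C)OO
Why: Selenium dioxide allylic oxidation (ene reaction then [2,3]-shift) is confined to the isopropenyl methyl because the three other alkenes are acceptor-substituted and the oxirane-bearing carbon has no allylic hydrogen, and MnO2 then oxidises only the primary allylic alcohol, so the secondary C-4 hydroxyl and all stereocentres are untouched.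

**Compound list**
1 | 2-methyl-2-vinyloxirane (racemic) | C=CC1(C)CO1 | starting material
2 | 3-methylbut-3-enoic acid | CC(=C)CC(=O)O | starting material
3 | (2E)-4-hydroxy-3-methylbut-2-en-1-yl 3-methylbut-3-enoate | CC(=C)CC(=O)OC/C=C(C)/CO | intermediate
4 | (2E)-4-[(2,2-dimethylpropanoyl)oxy]-3-methylbut-2-en-1-yl 3-methylbut-3-enoate | CC(=C)CC(=O)OC/C=C(C)/COC(=O)C(C)(C)C | intermediate
5 | E(O) boron ketene acetal of 4 carrying the (4R,5R)-diazaborolidine | C=C(C)/C=C(/OB1N(S(=O)(=O)c2cc(cc(c2)C(F)(F)F)C(F)(F)F)[C@H](c2ccccc2)[C@@H](c2ccccc2)N1S(=O)(=O)c1cc(cc(c1)C(F)(F)F)C(F)(F)F)\OC/C=C(C)/COC(=O)C(C)(C)C | intermediate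
6 | (2S,3S)-3-{[(2,2-dimethylpropanoyl)oxy]methyl}-3-methyl-2-(prop-1-en-2-yl)pent-4-enoic acid | OC(=O)[C@@H](C(C)=C)[C@](C)(C=C)COC(=O)C(C)(C)C | intermediate
7 | (2S,3S)-2-ethenyl-2-methyl-3-(prop-1-en-2-yl)butane-1,4-diol | OC[C@@H](C(C)=C)[C@](C)(C=C)CO | intermediate
8 | (2S,3S)-2-ethenyl-2-methyl-3-(prop-1-en-2-yl)-4-[(triethylsilyl)oxy]butan-1-ol | CC[Si](CC)(CC)OC[C@@H](C(C)=C)[C@](C)(C=C)CO | intermediate
9 | (2S,3S)-2-methyl-2-[(2S)-oxiran-2-yl]-3-(prop-1-en-2-yl)-4-[(triethylsilyl)oxy]butan-1-ol | CC[Si](CC)(CC)OC[C@@H](C(C)=C)[C@](C)([C@H]1CO1)CO | intermediate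
10 | (2R,3S)-2-methyl-2-[(2S)-oxiran-2-yl]-3-(prop-1-en-2-yl)-4-[(triethylsilyl)oxy]butanal | CC[Si](CC)(CC)OC[C@@H](C(C)=C)[C@](C)([C@H]1CO1)C=O | intermediate
11 | 3-methylideneoxolan-2-one (α-methylene-γ-butyrolactone) | C=C1CCOC1=O | starting material
12 | 3-[(benzenesulfonyl)methyl]-3-iodooxolan-2-one (racemic) | O=C1OCCC1(I)CS(=O)(=O)c1ccccc1 | intermediate
13 | 3-[(benzenesulfonyl)methyl]furan-2(5H)-one | O=C1OCC=C1CS(=O)(=O)c1ccccc1 | intermediate
14 | {3-[(benzenesulfonyl)methyl]furan-2-yl}oxy(trimethyl)silane | C[Si](C)(C)Oc1occc1CS(=O)(=O)c1ccccc1 | intermediate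
15 | trimethylsilyl ether of 16 | CC[Si](CC)(CC)OC[C@@H](C(C)=C)[C@](C)([C@H]1CO1)[C@H](O[Si](C)(C)C)[C@@H]1OC(=O)C(CS(=O)(=O)c2ccccc2)=C1 | intermediate
16 | (5R)-3-[(benzenesulfonyl)methyl]-5-{(1S,2S,3S)-1-hydroxy-2-methyl-2-[(2S)-oxiran-2-yl]-3-(prop-1-en-2-yl)-4-[(triethylsilyl)oxy]butyl}furan-2(5H)-one | CC[Si](CC)(CC)OC[C@@H](C(C)=C)[C@](C)([C@H]1CO1)[C@H](O)[C@@H]1OC(=O)C(CS(=O)(=O)c2ccccc2)=C1 | intermediate
17 | 2-methylprop-2-enoyl chloride | C=C(C)C(=O)Cl | starting material
18 | (1S,2R,3S)-1-{(2R)-4-[(benzenesulfonyl)methyl]-5-oxo-2,5-dihydrofuran-2-yl}-2-methyl-2-[(2S)-oxiran-2-yl]-3-(prop-1-en-2-yl)-4-[(triethylsilyl)oxy]butyl 2-methylprop-2-enoate | CC[Si](CC)(CC)OC[C@@H](C(C)=C)[C@](C)([C@H]1CO1)[C@H](OC(=O)C(C)=C)[C@@H]1OC(=O)C(CS(=O)(=O)c2ccccc2)=C1 | intermediate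
19 | (1S,2R,3S)-1-{(2R)-4-[(benzenesulfonyl)methyl]-5-oxo-2,5-dihydrofuran-2-yl}-2-methyl-2-[(2S)-oxiran-2-yl]-4-oxo-3-(prop-1-en-2-yl)butyl 2-methylprop-2-enoate | O=C[C@@H](C(C)=C)[C@](C)([C@H]1CO1)[C@H](OC(=O)C(C)=C)[C@@H]1OC(=O)C(CS(=O)(=O)c2ccccc2)=C1 | intermediate
20 | diiodosamarium ketyl of 19 (carbon radical at the former aldehyde carbon) | I[Sm](I)O[CH][C@@H](C(C)=C)[C@](C)([C@H]1CO1)[C@H](OC(=O)C(C)=C)[C@@H]1OC(=O)C(CS(=O)(=O)c2ccccc2)=C1 | intermediate
21 | cyclised C-3 lactonyl radical (C-4 diiodosamarium alkoxide) | C=C(C)C(=O)O[C@@H]1[C@@H]2OC(=O)[C](CS(=O)(=O)c3ccccc3)[C@@H]2[C@@H](O[Sm](I)I)[C@@H](C(C)=C)[C@]1(C)[C@H]1CO1 | intermediate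
22 | (3aR,4S,5S,6R,7S,7aR)-4-hydroxy-6-methyl-3-methylidene-6-[(2S)-oxiran-2-yl]-2-oxo-5-(prop-1-en-2-yl)octahydro-1-benzofuran-7-yl 2-methylprop-2-enoate | C=C(C)C(=O)O[C@@H]1[C@@H]2OC(=O)C(=C)[C@@H]2[C@@H](O)[C@@H](C(C)=C)[C@]1(C)[C@H]1CO1 | intermediate
23 | (3aR,4S,5S,6R,7S,7aR)-4-hydroxy-5-(3-hydroxyprop-1-en-2-yl)-6-methyl-3-methylidene-6-[(2S)-oxiran-2-yl]-2-oxooctahydro-1-benzofuran-7-yl 2-methylprop-2-enoate | C=C(C)C(=O)O[C@@H]1[C@@H]2OC(=O)C(=C)[C@@H]2[C@@H](O)[C@@H](C(=C)CO)[C@]1(C)[C@H]1CO1 | intermediate
24 | (3aR,4S,5R,6R,7S,7aR)-4-hydroxy-6-methyl-3-methylidene-6-[(2S)-oxiran-2-yl]-2-oxo-5-(3-oxoprop-1-en-2-yl)octahydro-1-benzofuran-7-yl 2-methylprop-2-enoate (CNP0124638.3) | C=C(C)C(=O)O[C@@H]1[C@@H]2OC(=O)C(=C)[C@@H]2[C@@H](O)[C@@H](C(=C)C=O)[C@]1(C)[C@H]1CO1 | target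

**Totals**
Total steps: 14. Longest linear sequence: 12 (steps 1–7 and 10–14); steps 8–9 make the furan fragment.

**Steps most likely to fail, each with one fallback**

Step 13 (key cyclisation). The ketyl may simply be reduced to the alcohol, SmI2 may over-reduce the new α-methylene lactone, or the Lewis-acidic samarium triiodide may open the oxirane. The fallback sets out from 19 and makes the ketyl by catalytic proton-coupled electron transfer instead of a stoichiometric metal: [Ir(ppy)2(dtbbpy)]PF6 (1 mol%), Hantzsch ester, diphenyl phosphate, blue light, THF, rt. The neutral ketyl closes the same bond; the lactonyl radical is then capped by hydrogen-atom transfer to give the sulfonylmethyl lactone F1 (if it fragments instead, 22 forms directly). Treating F1 with DBU in CH2Cl2 at 0 °C removes sulfinate by E1cB elimination and the route is rejoined at 22.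

Step 10 (vinylogous aldol). The risks are the wrong simple diastereoselectivity (threo instead of erythro), the wrong aldehyde face, and retro-aldol on the hindered aldehyde. The fallback sets out from 10 and 14 and uses BF3·OEt2 in CH2Cl2 at −78 °C, where the synclinal Diels–Alder-like transition state normally gives the threo adduct F2 (the C-7a epimer of 16) under the same Cornforth control at C-7. F2 is then equilibrated with Et3N in CH2Cl2 at rt through the achiral 2-hydroxyfuran dienolate; the erythro isomer is separated and F2 recycled, and the route is rejoined at 16. Whether erythro is the favoured isomer at equilibrium for this substrate is not known.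

Step 6 (directed epoxidation). The risk is low selectivity at the oxirane carbon if ligand and substrate are mismatched. The fallback sets out from 8 and uses achiral VO(acac)2 with t-BuOOH, which is still hydroxyl-directed and so still spares the isopropenyl group, to give 9 mixed with its oxirane epimer F3. Hydrolytic kinetic resolution with (S,S)-(salen)Co(OAc) and 0.5 equiv of water then converts the (R)-oxirane F3 into the triol F4, which is separated from unchanged 9, and the route is rejoined at 9.

**Further compounds**
F1 | step 13 | (3aR,4S,5S,6R,7S,7aR)-3-[(benzenesulfonyl)methyl]-4-hydroxy-6-methyl-6-[(2S)-oxiran-2-yl]-2-oxo-5-(prop-1-en-2-yl)octahydro-1-benzofuran-7-yl 2-methylprop-2-enoate (C-3 epimers) | C=C(C)C(=O)O[C@@H]1[C@@H]2OC(=O)C(CS(=O)(=O)c3ccccc3)[C@@H]2[C@@H](O)[C@@H](C(C)=C)[C@]1(C)[C@H]1CO1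
F2 | step 10 | (5S)-3-[(benzenesulfonyl)methyl]-5-{(1S,2S,3S)-1-hydroxy-2-methyl-2-[(2S)-oxiran-2-yl]-3-(prop-1-en-2-yl)-4-[(triethylsilyl)oxy]butyl}furan-2(5H)-one | CC[Si](CC)(CC)OC[C@@H](C(C)=C)[C@](C)([C@H]1CO1)[C@H](O)[C@H]1OC(=O)C(CS(=O)(=O)c2ccccc2)=C1
F3 | step 6 | (2S,3S)-2-methyl-2-[(2R)-oxiran-2-yl]-3-(prop-1-en-2-yl)-4-[(triethylsilyl)oxy]butan-1-ol | CC[Si](CC)(CC)OC[C@@H](C(C)=C)[C@](C)([C@@H]1CO1)CO
F4 | step 6 | (2R,3S,4S)-3-(hydroxymethyl)-3-methyl-4-(prop-1-en-2-yl)-5-[(triethylsilyl)oxy]pentane-1,2-diol | CC[Si](CC)(CC)OC[C@@H](C(C)=C)[C@](C)([C@@H](O)CO)CO
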